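The route rests on growing, not coupling, the benzene ring of the 8-hydroxychromone (primed unit) onto the finished 7-methoxychromone. That ring carries four contiguous substituents: aryl on C5', the ketone carbon on C4a', oxygens on C8a' and C8'. This pattern maps onto an aryl ynone plus a butadiene bearing two oxygens on C1 and one on C2. One cycloaddition with silanol loss forms C5'–C6' and C4a'–C8a', delivering arene, biaryl axis and the ortho-hydroxyacetophenone for the second pyranone together. The precursor is a but-3-yn-2-one whose alkyne terminus sits on C6 of 7-methoxy-2-(2-phenylethyl)chromone. Acyl migration, cyclodehydration and O-demethylation complete the target.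

Key step: step 6

Assumption: the target SMILES carries no stereodescriptor, so the C6–C5' axis is treated as configurationally unspecified and no atroposelective control is attempted. The two secondary carbinol building blocks are used as racemates because their stereocentres are erased on the way.

Step 1
Reactants: 1 1-(5-bromo-2-hydroxy-4-methoxyphenyl)ethanone; 2 ethyl 3-phenylpropanoate
Product: 4 6-bromo-7-methoxy-2-(2-phenylethyl)chromen-4-one, via bromo diketone 3 (not isolated)
Conditions: NaH (4 equiv), 2 (1.5 equiv), THF, reflux; then MeOH, conc. HCl, reflux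
Reagents that add atoms: none
Why: Crossed Claisen condensation of the phenoxide-enolate dianion of 1 with ester 2 should give the β-diketone, which under acid closes by attack of the phenol on the distal carbonyl and loss of water, the standard cyclodehydration route to 2-alkylchromones.

Step 2
Reactants: 4 6-bromo-7-methoxy-2-(2-phenylethyl)chromen-4-one; 5 but-3-yn-2-ol (racemic)
Product: 6 6-(3-hydroxybut-1-yn-1-yl)-7-methoxy-2-(2-phenylethyl)chromen-4-one (racemic)
Conditions: Pd(PPh3)2Cl2 (5 mol %), CuI (10 mol %), Et3N, DMF, 80 °C, Ar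
Reagents that add atoms: none
Why: Sonogashira coupling (oxidative addition of zerovalent palladium into C6–Br, transmetalation from the copper acetylide, reductive elimination) is established for 6-bromochromones, a tertiary amine is used because secondary amines open the pyranone, and the racemic carbinol centre is of no consequence since step 3 erases it.

Step 3
Reactants: 6 6-(3-hydroxybut-1-yn-1-yl)-7-methoxy-2-(2-phenylethyl)chromen-4-one
Product: 7 4-[7-methoxy-4-oxo-2-(2-phenylethyl)chromen-6-yl]but-3-yn-2-one
Conditions: activated MnO2 (15 equiv), CH2Cl2, rt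
Reagents that add atoms: none
Why: Heterogeneous MnO2 oxidation is selective for activated (here propargylic) alcohols and runs under neutral conditions, so the Michael-sensitive ynone never meets base or nucleophile.

Step 4
Reactants: 8 2-hydroxybut-3-enoic acid (racemic)
Product: 9 trimethylsilyl 2-(trimethylsilyloxy)but-3-enoate (racemic)
Conditions: HMDS (1.2 equiv), Me3SiCl (cat.), CH2Cl2, reflux; distillation
Reagents that add atoms: hexamethyldisilazane, C[Si](C)(C)N[Si](C)(C)C
Why: Silylation of both acidic OH groups by HMDS releases only ammonia and avoids the stronger amine bases that could shift the double bond into conjugation; the racemic C2 centre is planarised in step 5.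

Step 5
Reactants: 9 trimethylsilyl 2-(trimethylsilyloxy)but-3-enoate
Product: 10 1,1,2-tris(trimethylsilyloxy)buta-1,3-diene
Conditions: LDA (commercial solution, 1.1 equiv), THF, −78 °C; Me3SiCl (1.3 equiv), −78 °C to rt; pentane, filtration, bulb-to-bulb distillation
Reagents that add atoms: chlorotrimethylsilane, C[Si](C)(C)Cl
Why: Enolate O-silylation (silyl ketene acetal formation): LDA removes the doubly activated allylic α-proton of the silyl ester and the hard electrophile Me3SiCl traps the dienolate on oxygen, the same operation that turns bis-silylated glycolic acid into tris(trimethylsilyloxy)ethene, and no double-bond isomers arise because C1 carries two identical groups.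

Step 6
Reactants: 7 4-[7-methoxy-4-oxo-2-(2-phenylethyl)chromen-6-yl]but-3-yn-2-one; 10 1,1,2-tris(trimethylsilyloxy)buta-1,3-diene
Product: 13 6-(2-acetyl-3,4-dihydroxyphenyl)-7-methoxy-2-(2-phenylethyl)chromen-4-one, via cycloadduct 11 (not isolated), via bis-silyl ether 12 (not isolated)
Conditions: 10 (3 equiv), toluene (1 M), sealed tube, 110 °C, Ar; then 1 M HCl, THF, rt
Reagents that add atoms: none
Why: Proposed new method: three silyloxy donors raise the HOMO of 10 and the acetyl group lowers the LUMO of 7, so a concerted but strongly asynchronous normal-demand [4+2] cycloaddition is expected, in which the unsubstituted CH2 terminus (C4 of 10) bonds first to the aryl-bearing β-carbon (future C5') and the ketene-acetal carbon then closes onto the acyl-bearing α-carbon (future C4a'). The closest known reaction type is the Diels–Alder benzannulation of vinylketene acetals (Brassard-type dienes) with alkynones and alkynoates, which aromatise by losing alcohol or silanol, whereas a 1,1,2-trioxygenated diene has not been used in this way. The single new ring, the carbocycle C4a'–C5'–C6'–C7'–C8'–C8a', closes in the intermolecular [4+2] mode; adduct 11 then ionises one geminal silyloxy group at C8a' and loses a C6' proton (formal 1,4-elimination of Me3SiOH) to give arene 12, whose two aryl silyl ethers are hydrolysed in the acidic work-up. No stereocentre is created, since C8a' of 11 bears two identical groups and becomes planar on aromatisation. The selectivity needed is regiochemical: two donors on C1 override the opposing single donor on C2 and put the largest HOMO coefficient on C4, matching the largest LUMO coefficient at the ynone β-carbon, and because both C1 oxygens carry the same silyl group either one may leave without changing the product. Chemoselectivity rests on the ynone being far more electrophilic than the C2=C3 bond of the chromone and on Lewis-acid-free thermal conditions that suppress Mukaiyama-type additions.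

Step 7
Reactants: 13 6-(2-acetyl-3,4-dihydroxyphenyl)-7-methoxy-2-(2-phenylethyl)chromen-4-one; 14 3-phenylpropanoyl chloride
Product: 15 3-acetyl-4-[7-methoxy-4-oxo-2-(2-phenylethyl)chromen-6-yl]benzene-1,2-diyl bis(3-phenylpropanoate)
Conditions: 14 (2.5 equiv), pyridine (5 equiv), DMAP (10 mol %), CH2Cl2, 0 °C to rt
Reagents that add atoms: none
Why: DMAP-catalysed esterification with an excess of acid chloride should acylate both the free C8' phenol and the hydrogen-bonded, hindered C8a' phenol, which places the acyl donor next to the acetyl group and masks the oxidation-prone catechol.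

Step 8
Reactants: 15 3-acetyl-4-[7-methoxy-4-oxo-2-(2-phenylethyl)chromen-6-yl]benzene-1,2-diyl bis(3-phenylpropanoate)
Product: 17 6-[8-hydroxy-4-oxo-2-(2-phenylethyl)chromen-5-yl]-7-methoxy-2-(2-phenylethyl)chromen-4-one, via ester diketone 16 (not isolated)
Conditions: KOtBu (3 equiv), THF (dilute), 0 °C to rt; then MeOH, conc. HCl, reflux
Reagents that add atoms: none
Why: Baker–Venkataraman O-to-C acyl migration: the acetyl enolate attacks the neighbouring C8a' ester through a six-membered transition state, and acidic methanol then cyclodehydrates the β-diketone to the pyranone and transesterifies whichever catechol oxygen still holds the spare acyl group, so any acyl scrambling between the two oxygens converges on one product.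

Step 9
Reactants: 17 6-[8-hydroxy-4-oxo-2-(2-phenylethyl)chromen-5-yl]-7-methoxy-2-(2-phenylethyl)chromen-4-one
Product: 18 7-hydroxy-6-[8-hydroxy-4-oxo-2-(2-phenylethyl)chromen-5-yl]-2-(2-phenylethyl)chromen-4-one (target)
Conditions: BBr3 (6 equiv), CH2Cl2, −78 °C to rt; then H2O
Reagents that add atoms: none
Why: Lewis-acid ether cleavage: BBr3 binds the aryl methyl ether oxygen and bromide removes the methyl group by SN2, a standard unmasking of 7-methoxychromones that leaves the pyranones, the phenol and the saturated side chains untouched.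

Compound list
1 | 1-(5-bromo-2-hydroxy-4-methoxyphenyl)ethanone | CC(=O)c1cc(Br)c(OC)cc1O | starting material
2 | ethyl 3-phenylpropanoate | CCOC(=O)CCc1ccccc1 | starting material
3 | 1-(5-bromo-2-hydroxy-4-methoxyphenyl)-5-phenylpentane-1,3-dione | COc1cc(O)c(cc1Br)C(=O)CC(=O)CCc1ccccc1 | intermediate
4 | 6-bromo-7-methoxy-2-(2-phenylethyl)chromen-4-one | COc1cc2oc(CCc3ccccc3)cc(=O)c2cc1Br | intermediate
5 | but-3-yn-2-ol (racemic) | CC(O)C#C | starting material
6 | 6-(3-hydroxybut-1-yn-1-yl)-7-methoxy-2-(2-phenylethyl)chromen-4-one (racemic) | COc1cc2oc(CCc3ccccc3)cc(=O)c2cc1C#CC(C)O | intermediate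
7 | 4-[7-methoxy-4-oxo-2-(2-phenylethyl)chromen-6-yl]but-3-yn-2-one | CC(=O)C#Cc1cc2c(=O)cc(CCc3ccccc3)oc2cc1OC | intermediate
8 | 2-hydroxybut-3-enoic acid (racemic) | OC(C=C)C(=O)O | starting material
9 | trimethylsilyl 2-(trimethylsilyloxy)but-3-enoate (racemic) | C=CC(O[Si](C)(C)C)C(=O)O[Si](C)(C)C | intermediate
10 | 1,1,2-tris(trimethylsilyloxy)buta-1,3-diene | C=CC(O[Si](C)(C)C)=C(O[Si](C)(C)C)O[Si](C)(C)C | intermediate
11 | 6-[2-acetyl-3,3,4-tris(trimethylsilyloxy)cyclohexa-1,4-dien-1-yl]-7-methoxy-2-(2-phenylethyl)chromen-4-one | CC(=O)C1=C(CC=C(O[Si](C)(C)C)C1(O[Si](C)(C)C)O[Si](C)(C)C)c1cc2c(=O)cc(CCc3ccccc3)oc2cc1OC | intermediate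
12 | 6-[2-acetyl-3,4-bis(trimethylsilyloxy)phenyl]-7-methoxy-2-(2-phenylethyl)chromen-4-one | CC(=O)c1c(O[Si](C)(C)C)c(O[Si](C)(C)C)ccc1-c1cc2c(=O)cc(CCc3ccccc3)oc2cc1OC | intermediate
13 | 6-(2-acetyl-3,4-dihydroxyphenyl)-7-methoxy-2-(2-phenylethyl)chromen-4-one | CC(=O)c1c(O)c(O)ccc1-c1cc2c(=O)cc(CCc3ccccc3)oc2cc1OC | intermediate
14 | 3-phenylpropanoyl chloride | O=C(Cl)CCc1ccccc1 | starting material
15 | 3-acetyl-4-[7-methoxy-4-oxo-2-(2-phenylethyl)chromen-6-yl]benzene-1,2-diyl bis(3-phenylpropanoate) | CC(=O)c1c(OC(=O)CCc2ccccc2)c(OC(=O)CCc2ccccc2)ccc1-c1cc2c(=O)cc(CCc3ccccc3)oc2cc1OC | intermediate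
16 | 2-hydroxy-4-[7-methoxy-4-oxo-2-(2-phenylethyl)chromen-6-yl]-3-(3-oxo-5-phenylpentanoyl)phenyl 3-phenylpropanoate | COc1cc2oc(CCc3ccccc3)cc(=O)c2cc1-c1ccc(OC(=O)CCc2ccccc2)c(O)c1C(=O)CC(=O)CCc1ccccc1 | intermediate
17 | 6-[8-hydroxy-4-oxo-2-(2-phenylethyl)chromen-5-yl]-7-methoxy-2-(2-phenylethyl)chromen-4-one | COc1cc2oc(CCc3ccccc3)cc(=O)c2cc1-c1ccc(O)c2oc(CCc3ccccc3)cc(=O)c12 | intermediate
18 | 7-hydroxy-6-[8-hydroxy-4-oxo-2-(2-phenylethyl)chromen-5-yl]-2-(2-phenylethyl)chromen-4-one | O=c1cc(CCc2ccccc2)oc2cc(O)c(-c3ccc(O)c4oc(CCc5ccccc5)cc(=O)c34)cc12 | target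

Total step count: 9. Longest linear sequence: 7 (steps 1, 2, 3, 6, 7, 8, 9); steps 4 and 5 form the short diene branch.

Steps most likely to fail

Step 6 (new method).
- **What may go wrong:**
  - The cycloaddition may be too slow, because the ortho methoxy group and the para ring oxygen feed electron density into the alkyne β-carbon and both reacting termini are crowded.
  - Other processes could then take over:
    - thermal or protolytic decay of the diene;
    - [2+2] addition across the ketene-acetal double bond;
    - arrest at the open-chain conjugate-addition stage;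
    - leakage into the opposite regiochemical orientation.
- **Fallback:** known chemistry, with the biaryl bond made by cross-coupling instead of ring growth. It sets out from 4 and comes back at 13.
  - Miyaura borylation of 4 (B2pin2, Pd(dppf)Cl2, KOAc, dioxane, 90 °C) should give 7-methoxy-2-(2-phenylethyl)-6-(4,4,5,5-tetramethyl-1,3,2-dioxaborolan-2-yl)chromen-4-one F1.
  - Commercial 5-bromo-1,3-benzodioxole is lithiated by LDA (THF, −78 °C) at C4, between oxygen and bromine, and quenched with N-methoxy-N-methylacetamide to give 1-(5-bromo-1,3-benzodioxol-4-yl)ethanone F2.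
  - Suzuki–Miyaura coupling of the two (Pd(OAc)2, SPhos, K3PO4, toluene/H2O, 90 °C; only one ortho substituent on each ring) should give 6-(4-acetyl-1,3-benzodioxol-5-yl)-7-methoxy-2-(2-phenylethyl)chromen-4-one F3.
  - BCl3 (CH2Cl2, −78 to 0 °C) opens methylenedioxy rings in preference to aryl methyl ethers and is guided here by the ortho acetyl group. It should release catechol 13.

Step 8.
- **What may go wrong:**
  - base-induced loss of the ester groups before migration;
  - intermolecular acyl transfer to the acidic side-chain methylene at C2 of the finished chromone;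
  - slow enolate attack from the crowded, twisted acetyl group.
- **Fallback:** the carbon chain is brought in as an aldehyde under amine catalysis, with no strong base and no ester. It sets out from 13 and comes back at 17.
  - Kabbe condensation of 13 with 3-phenylpropanal (pyrrolidine, MeOH, 60 °C) proceeds by aldol condensation and then oxa-Michael closure by the C8a' phenol. It should give racemic 6-[8-hydroxy-4-oxo-2-(2-phenylethyl)-2,3-dihydrochromen-5-yl]-7-methoxy-2-(2-phenylethyl)chromen-4-one F4.
  - DDQ (dioxane, reflux) dehydrogenates this across C2'–C3' to 17.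

Step 9.
- **What may go wrong:**
  - incomplete ether cleavage, because BBr3 is sequestered by two pyranone carbonyls and the phenol;
  - degradation or poor recovery of the polar bis-chromone when the conditions are forced.
- **Fallback:** the protecting-group plan is changed so that the last operation is a mild methanolysis. It sets out from 13 and comes back at 18.
  - Demethylation is moved forward to the sturdier 13 (BBr3, CH2Cl2, −78 °C to rt) to give 6-(2-acetyl-3,4-dihydroxyphenyl)-7-hydroxy-2-(2-phenylethyl)chromen-4-one F5.
  - All three phenols are acylated with 14 (3.5 equiv, pyridine, DMAP, CH2Cl2) to give 3-acetyl-4-[4-oxo-2-(2-phenylethyl)-7-(3-phenylpropanoyloxy)chromen-6-yl]benzene-1,2-diyl bis(3-phenylpropanoate) F6.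
  - KOtBu in THF effects the acyl migration to 6-[3-hydroxy-2-(3-oxo-5-phenylpentanoyl)-4-(3-phenylpropanoyloxy)phenyl]-4-oxo-2-(2-phenylethyl)chromen-7-yl 3-phenylpropanoate F7.
  - This is not isolated. HCl in refluxing MeOH closes the pyranone and removes both remaining esters to give 18 directly.

Further compounds
F1 | step 6 | 7-methoxy-2-(2-phenylethyl)-6-(4,4,5,5-tetramethyl-1,3,2-dioxaborolan-2-yl)chromen-4-one | COc1cc2oc(CCc3ccccc3)cc(=O)c2cc1B1OC(C)(C)C(C)(C)O1
F2 | step 6 | 1-(5-bromo-1,3-benzodioxol-4-yl)ethanone | CC(=O)c1c(Br)ccc2OCOc12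
F3 | step 6 | 6-(4-acetyl-1,3-benzodioxol-5-yl)-7-methoxy-2-(2-phenylethyl)chromen-4-one | CC(=O)c1c(ccc2OCOc12)-c1cc2c(=O)cc(CCc3ccccc3)oc2cc1OC
F4 | step 8 | 6-[8-hydroxy-4-oxo-2-(2-phenylethyl)-2,3-dihydrochromen-5-yl]-7-methoxy-2-(2-phenylethyl)chromen-4-one (racemic) | COc1cc2oc(CCc3ccccc3)cc(=O)c2cc1-c1ccc(O)c2OC(CCc3ccccc3)CC(=O)c12
F5 | step 9 | 6-(2-acetyl-3,4-dihydroxyphenyl)-7-hydroxy-2-(2-phenylethyl)chromen-4-one | CC(=O)c1c(O)c(O)ccc1-c1cc2c(=O)cc(CCc3ccccc3)oc2cc1O
F6 | step 9 | 3-acetyl-4-[4-oxo-2-(2-phenylethyl)-7-(3-phenylpropanoyloxy)chromen-6-yl]benzene-1,2-diyl bis(3-phenylpropanoate) | CC(=O)c1c(OC(=O)CCc2ccccc2)c(OC(=O)CCc2ccccc2)ccc1-c1cc2c(=O)cc(CCc3ccccc3)oc2cc1OC(=O)CCc1ccccc1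
F7 | step 9 | 6-[3-hydroxy-2-(3-oxo-5-phenylpentanoyl)-4-(3-phenylpropanoyloxy)phenyl]-4-oxo-2-(2-phenylethyl)chromen-7-yl 3-phenylpropanoate | O=C(CCc1ccccc1)Oc1cc2oc(CCc3ccccc3)cc(=O)c2cc1-c1ccc(OC(=O)CCc2ccccc2)c(O)c1C(=O)CC(=O)CCc1ccccc1
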